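**Retrosynthetic overview**
- The four benzyl ethers and one aryl acetate come off last. Before that, the oxygen between C3 of ring C and the vanilloyl carbonyl is excised (retro-Baeyer–Villiger) to leave a cis-3-aroylflavan.
- The strategy rests on the C3–O–C(=O)–aryl ester on ring C, cis to ring B at C2. Without the bridging oxygen it is a C3–C(=O)–aryl ketone, and a carbon substituent at C3 can be set cis to ring B by adding hydrogen to a C3=C4 alkene from the face away from ring B.
- The 3-aroyl-2H-chromene is reached from a 2H-chromene-3-carbaldehyde by aryl Grignard addition and oxidation. The silyl-to-acetyl exchange is done at the enone stage, before C3 becomes stereogenic.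
- Ring C is the only ring formed: an amine-catalysed oxa-Michael/aldol condensation joins a 4,6-dibenzyloxysalicylaldehyde (ring A) to a 3,4-dibenzyloxycinnamaldehyde (ring B) and sets C2. Rings A, B and the vanilloyl ring are bought.

Key step: step 9

Remark: 3,5-dibenzyloxyphenol, 3,4-dibenzyloxybenzaldehyde and 4-bromo-2-methoxyphenol are taken as purchasable.
Remark: the sense of induction in step 3 follows the usual facial-shielding model for diarylprolinol silyl ether iminium ions; should the rotation of the product show the opposite sense, the enantiomeric catalyst would be used.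

**Step 1**
Reactants: 1 3,5-dibenzyloxyphenol
Product: 2 2-hydroxy-4,6-dibenzyloxybenzaldehyde
Conditions: MgCl2, Et3N, (CH2O)n, MeCN, reflux; then 1 M HCl
Reagents that add atoms: paraformaldehyde (as formaldehyde), C=O
Why: Magnesium-phenoxide-directed ortho-formylation (Casnati–Skattebøl) delivers formaldehyde only ortho to the phenol and a second formaldehyde oxidises the benzylic alkoxide by hydride transfer; the two ortho positions of 1 are equivalent, so one aldehyde should form.

**Step 2**
Reactants: 3 3,4-dibenzyloxybenzaldehyde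
Product: 4 (E)-3-(3,4-dibenzyloxyphenyl)prop-2-enal
Conditions: Ph3P=CHCHO (1.1 equiv), toluene, 80 °C
Reagents that add atoms: (triphenylphosphoranylidene)acetaldehyde, O=CC=P(c1ccccc1)(c1ccccc1)c1ccccc1
Why: Wittig olefination with a stabilised formyl ylide should give the E enal, and the small excess of ylide holds back a second homologation.

**Step 3**
Reactants: 2 2-hydroxy-4,6-dibenzyloxybenzaldehyde; 4 (E)-3-(3,4-dibenzyloxyphenyl)prop-2-enal
Product: 5 (R)-5,7-dibenzyloxy-2-(3,4-dibenzyloxyphenyl)-2H-chromene-3-carbaldehyde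
Conditions: (S)-2-[diphenyl(trimethylsilyloxy)methyl]pyrrolidine (20 mol%), 2-nitrobenzoic acid (20 mol%), 4 Å MS, toluene, rt
Reagents that add atoms: none
Why: Iminium/enamine-catalysed domino oxa-Michael/aldol condensation, in which the diphenyl(silyloxy)methyl group shields one face of the E-iminium ion so that the phenol oxygen adds to the Si face of the enal β-carbon (C2 set R by the catalyst), and aldol closure onto the salicylaldehyde carbonyl with loss of water forms ring C.

**Step 4**
Reactants: 6 4-bromo-2-methoxyphenol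
Product: 7 (4-bromo-2-methoxyphenoxy)(tert-butyl)dimethylsilane
Conditions: TBSCl, imidazole, DMF, rt
Reagents that add atoms: tert-butyldimethylsilyl chloride, CC(C)(C)[Si](C)(C)Cl
Why: Imidazole-promoted silylation of a phenol gives an aryl silyl ether that tolerates magnesium insertion.

**Step 5**
Reactants: 7 (4-bromo-2-methoxyphenoxy)(tert-butyl)dimethylsilane; 5 (R)-5,7-dibenzyloxy-2-(3,4-dibenzyloxyphenyl)-2H-chromene-3-carbaldehyde
Product: 9 [(2R)-5,7-dibenzyloxy-2-(3,4-dibenzyloxyphenyl)-2H-chromen-3-yl][4-(tert-butyldimethylsilyloxy)-3-methoxyphenyl]methanol (both carbinol epimers), via aryl Grignard reagent 8 (not isolated)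
Conditions: 7, Mg turnings (I2 crystal), THF, reflux; then 5, THF, −78 to 0 °C; sat. aq. NH4Cl
Reagents that add atoms: none
Why: Magnesium insertion into the aryl bromide followed by Grignard 1,2-addition to the enal carbonyl should give the allylic alcohol, whose new carbinol centre is formed unselectively and is destroyed in step 6.

**Step 6**
Reactants: 9 [(2R)-5,7-dibenzyloxy-2-(3,4-dibenzyloxyphenyl)-2H-chromen-3-yl][4-(tert-butyldimethylsilyloxy)-3-methoxyphenyl]methanol
Product: 10 [(2R)-5,7-dibenzyloxy-2-(3,4-dibenzyloxyphenyl)-2H-chromen-3-yl][4-(tert-butyldimethylsilyloxy)-3-methoxyphenyl]methanone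
Conditions: activated MnO2 (excess), CH2Cl2, rt
Reagents that add atoms: none
Why: MnO2 oxidation of a doubly activated (allylic and benzylic) alcohol proceeds under neutral conditions that leave C2, the silyl ether and the benzyl ethers untouched.

**Step 7**
Reactants: 10 [(2R)-5,7-dibenzyloxy-2-(3,4-dibenzyloxyphenyl)-2H-chromen-3-yl][4-(tert-butyldimethylsilyloxy)-3-methoxyphenyl]methanone
Product: 12 4-{[(2R)-5,7-dibenzyloxy-2-(3,4-dibenzyloxyphenyl)-2H-chromen-3-yl]carbonyl}-2-methoxyphenyl acetate, via free phenol 11 (not isolated)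
Conditions: TBAF, AcOH, THF, 0 °C; then Ac2O, Et3N, DMAP (cat.), 0 °C to rt
Reagents that add atoms: acetic anhydride, CC(=O)OC(C)=O
Why: Buffered fluoride desilylation and DMAP-catalysed acetylation in one flask exchange the donor silyl ether for the acceptor acetate while C3 is still sp2, so that no epimerisable centre is exposed to fluoride or amine.

**Step 8**
Reactants: 12 4-{[(2R)-5,7-dibenzyloxy-2-(3,4-dibenzyloxyphenyl)-2H-chromen-3-yl]carbonyl}-2-methoxyphenyl acetate
Product: 13 (2S,3R)-3-(4-acetoxy-3-methoxybenzoyl)-5,7-dibenzyloxy-2-(3,4-dibenzyloxyphenyl)chroman (2,3-cis)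
Conditions: H2 (1 atm), 10% Pd/C, Ph2S (cat.), EtOAc, rt
Reagents that add atoms: none
Why: Heterogeneous hydrogenation on sulfide-poisoned Pd/C should add H2 syn to the C3=C4 bond from the face opposite the pseudo-axial C2 aryl group, which puts the C3 hydrogen trans and the aroyl group cis to ring B (C3 set R by substrate control), while the poison suppresses benzyl ether hydrogenolysis and ketone reduction.

**Step 9**
Reactants: 13 (2S,3R)-3-(4-acetoxy-3-methoxybenzoyl)-5,7-dibenzyloxy-2-(3,4-dibenzyloxyphenyl)chroman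
Product: 14 (2R,3R)-5,7-dibenzyloxy-2-(3,4-dibenzyloxyphenyl)chroman-3-yl 4-acetoxy-3-methoxybenzoate
Conditions: mCPBA (acid-free, 3 equiv), solid NaHCO3, CH2Cl2, 0 °C to rt, dark
Reagents that add atoms: m-chloroperbenzoic acid, O=C(OO)c1cccc(Cl)c1
Why: Baeyer–Villiger oxidation: the peracid adds to the aryl ketone to give a tetrahedral peroxy hemiketal, and the group antiperiplanar to the O–O bond shifts from carbon to oxygen as 3-chlorobenzoate leaves. The closest known case is the peracid oxidation of secondary-alkyl aryl ketones such as cyclohexyl phenyl ketone to the sec-alkyl benzoates. No ring is closed and no new stereocentre is made: C3 migrates with retention, so the cis relation to ring B from step 8 is carried into the C3–O bond and C3 stays R (C2 becomes R only through the change in priorities). The step needs C3 to migrate in preference to the aryl group; a secondary alkyl carbon is the better migrating group, and the aryl ring carries a para-acetoxy and a meta-methoxy group instead of a strong para donor. It also needs the ketone to react before rings A and B are hydroxylated and before C3 epimerises, which is why acid-free peracid, a solid bicarbonate buffer, low temperature and exclusion of light are chosen.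

**Step 10**
Reactants: 14 (2R,3R)-5,7-dibenzyloxy-2-(3,4-dibenzyloxyphenyl)chroman-3-yl 4-acetoxy-3-methoxybenzoate
Product: 15 (2R,3R)-5,7-dibenzyloxy-2-(3,4-dibenzyloxyphenyl)chroman-3-yl 4-hydroxy-3-methoxybenzoate
Conditions: N2H4·AcOH, DMF, rt
Reagents that add atoms: none
Why: Chemoselective hydrazinolysis cleaves the phenolic acetate, a far better acyl donor than the hindered secondary-alkyl benzoate at C3, under near-neutral conditions.

**Step 11**
Reactants: 15 (2R,3R)-5,7-dibenzyloxy-2-(3,4-dibenzyloxyphenyl)chroman-3-yl 4-hydroxy-3-methoxybenzoate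
Product: 16 (2R,3R)-2-(3,4-dihydroxyphenyl)-5,7-dihydroxychroman-3-yl 4-hydroxy-3-methoxybenzoate (CNP0302437.1)
Conditions: H2 (1 atm), 20% Pd(OH)2/C, THF/MeOH, rt, then filtration under argon
Reagents that add atoms: none
Why: Catalytic hydrogenolysis removes the four benzyl ethers as toluene, while the C3 ester and the cyclic C2–O1 ether are expected to survive at ambient pressure in neutral solvent.

**Compound list**
1 | 3,5-dibenzyloxyphenol | Oc1cc(OCc2ccccc2)cc(OCc2ccccc2)c1 | starting material
2 | 2-hydroxy-4,6-dibenzyloxybenzaldehyde | O=Cc1c(O)cc(OCc2ccccc2)cc1OCc1ccccc1 | intermediate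
3 | 3,4-dibenzyloxybenzaldehyde | O=Cc1ccc(OCc2ccccc2)c(OCc2ccccc2)c1 | starting material
4 | (E)-3-(3,4-dibenzyloxyphenyl)prop-2-enal | O=C/C=C/c1ccc(OCc2ccccc2)c(OCc2ccccc2)c1 | intermediate
5 | (R)-5,7-dibenzyloxy-2-(3,4-dibenzyloxyphenyl)-2H-chromene-3-carbaldehyde | O=CC1=Cc2c(OCc3ccccc3)cc(OCc3ccccc3)cc2O[C@@H]1c1ccc(OCc2ccccc2)c(OCc2ccccc2)c1 | intermediate
6 | 4-bromo-2-methoxyphenol | COc1cc(Br)ccc1O | starting material
7 | (4-bromo-2-methoxyphenoxy)(tert-butyl)dimethylsilane | COc1cc(Br)ccc1O[Si](C)(C)C(C)(C)C | intermediate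
8 | [4-(tert-butyldimethylsilyloxy)-3-methoxyphenyl]magnesium bromide (not isolated) | COc1cc([Mg]Br)ccc1O[Si](C)(C)C(C)(C)C | intermediate
9 | [(2R)-5,7-dibenzyloxy-2-(3,4-dibenzyloxyphenyl)-2H-chromen-3-yl][4-(tert-butyldimethylsilyloxy)-3-methoxyphenyl]methanol, both carbinol epimers | COc1cc(C(O)C2=Cc3c(OCc4ccccc4)cc(OCc4ccccc4)cc3O[C@@H]2c2ccc(OCc3ccccc3)c(OCc3ccccc3)c2)ccc1O[Si](C)(C)C(C)(C)C | intermediate
10 | [(2R)-5,7-dibenzyloxy-2-(3,4-dibenzyloxyphenyl)-2H-chromen-3-yl][4-(tert-butyldimethylsilyloxy)-3-methoxyphenyl]methanone | COc1cc(C(=O)C2=Cc3c(OCc4ccccc4)cc(OCc4ccccc4)cc3O[C@@H]2c2ccc(OCc3ccccc3)c(OCc3ccccc3)c2)ccc1O[Si](C)(C)C(C)(C)C | intermediate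
11 | [(2R)-5,7-dibenzyloxy-2-(3,4-dibenzyloxyphenyl)-2H-chromen-3-yl](4-hydroxy-3-methoxyphenyl)methanone (not isolated) | COc1cc(C(=O)C2=Cc3c(OCc4ccccc4)cc(OCc4ccccc4)cc3O[C@@H]2c2ccc(OCc3ccccc3)c(OCc3ccccc3)c2)ccc1O | intermediate
12 | 4-{[(2R)-5,7-dibenzyloxy-2-(3,4-dibenzyloxyphenyl)-2H-chromen-3-yl]carbonyl}-2-methoxyphenyl acetate | COc1cc(C(=O)C2=Cc3c(OCc4ccccc4)cc(OCc4ccccc4)cc3O[C@@H]2c2ccc(OCc3ccccc3)c(OCc3ccccc3)c2)ccc1OC(C)=O | intermediate
13 | (2S,3R)-3-(4-acetoxy-3-methoxybenzoyl)-5,7-dibenzyloxy-2-(3,4-dibenzyloxyphenyl)chroman | COc1cc(C(=O)[C@@H]2Cc3c(OCc4ccccc4)cc(OCc4ccccc4)cc3O[C@@H]2c2ccc(OCc3ccccc3)c(OCc3ccccc3)c2)ccc1OC(C)=O | intermediate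
14 | (2R,3R)-5,7-dibenzyloxy-2-(3,4-dibenzyloxyphenyl)chroman-3-yl 4-acetoxy-3-methoxybenzoate | COc1cc(C(=O)O[C@@H]2Cc3c(OCc4ccccc4)cc(OCc4ccccc4)cc3O[C@@H]2c2ccc(OCc3ccccc3)c(OCc3ccccc3)c2)ccc1OC(C)=O | intermediate
15 | (2R,3R)-5,7-dibenzyloxy-2-(3,4-dibenzyloxyphenyl)chroman-3-yl 4-hydroxy-3-methoxybenzoate | COc1cc(C(=O)O[C@@H]2Cc3c(OCc4ccccc4)cc(OCc4ccccc4)cc3O[C@@H]2c2ccc(OCc3ccccc3)c(OCc3ccccc3)c2)ccc1O | intermediate
16 | (2R,3R)-2-(3,4-dihydroxyphenyl)-5,7-dihydroxychroman-3-yl 4-hydroxy-3-methoxybenzoate | COc1cc(C(=O)O[C@@H]2Cc3c(O)cc(O)cc3O[C@@H]2c2ccc(O)c(O)c2)ccc1O | target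

**Step count**
Total: 11 steps. Longest linear sequence: 9 steps (1 → 2 → 5 → 9 → 10 → 12 → 13 → 14 → 15 → 16).

**Steps most likely to fail**

1. Step 9 (Baeyer–Villiger). Oxygen insertion at the hindered aryl ketone may be slow, which would give the peracid time to hydroxylate the electron-rich rings A and B. Part of the material may also follow the aryl-migration path, and C3 may epimerise (or ring C open by β-elimination of the O1 phenoxide) before it is oxidised.
Fallback, from 5 back to 14, with the C3 oxygen introduced as a ketone and no peracid used. Chlorite oxidation of 5 (NaClO2, NaH2PO4, 2-methyl-2-butene, t-BuOH/THF/H2O) should give (R)-5,7-dibenzyloxy-2-(3,4-dibenzyloxyphenyl)-2H-chromene-3-carboxylic acid F1. Diphenylphosphoryl azide and Et3N in toluene should convert it into the acyl azide F2, which on warming to 80 °C should rearrange (Curtius) to the vinyl isocyanate F3. Hydrolysis with dilute HCl in THF should then give the (2R)-flavan-3-one F4, the standard route from chromene-3-carboxylic acids to chroman-3-ones. Reduction with LiBH(s-Bu)3 and LiBr in THF at −78 °C should deliver hydride anti to ring B and give the cis alcohol 5,7,3',4'-tetra-O-benzylepicatechin F5. Carbodiimide esterification of F5 with purchased 4-acetoxy-3-methoxybenzoic acid (EDC·HCl, DMAP, CH2Cl2) should return 14.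

2. Step 8 (hydrogenation). The C3=C4 bond may migrate on the metal into conjugation with O1, which would erase C2. The allylic, benzylic C2–O1 bond or a benzyl ether may be hydrogenolysed, or hydrogen may be delivered with insufficient facial bias.
Fallback, from 12 back to 13, by hydride conjugate addition and kinetic protonation in place of H2 on a metal surface. Copper hydride catalysis ([(Ph3P)CuH]6 cat., PhMe2SiH, toluene, rt) should add hydride to C4 and give the dimethylphenylsilyl enol ether F6. Desilylative protonation with Et3N·3HF in THF at −40 °C should place the proton on C3 from the face away from ring B and give the cis ketone 13.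

3. Step 3 (domino oxa-Michael/aldol). Aldol closure onto the electron-rich, doubly ortho-substituted aldehyde may be sluggish with the bulky catalyst, and reversible oxa-Michael addition before closure may erode the enantiomeric purity at C2.
Fallback, from 2 and 4 back to 5, by resolution in place of asymmetric catalysis. Condensation with the unhindered pyrrolidine/benzoic acid pair in toluene should give the racemic aldehyde F7. Preparative chromatography on an amylose tris(3,5-dimethylphenylcarbamate) phase should separate 5 from its (S)-enantiomer F8, which is discarded.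

**Further compounds**
F1 | step 9 | (R)-5,7-dibenzyloxy-2-(3,4-dibenzyloxyphenyl)-2H-chromene-3-carboxylic acid | O=C(O)C1=Cc2c(OCc3ccccc3)cc(OCc3ccccc3)cc2O[C@@H]1c1ccc(OCc2ccccc2)c(OCc2ccccc2)c1
F2 | step 9 | (R)-5,7-dibenzyloxy-2-(3,4-dibenzyloxyphenyl)-2H-chromene-3-carbonyl azide | [N-]=[N+]=NC(=O)C1=Cc2c(OCc3ccccc3)cc(OCc3ccccc3)cc2O[C@@H]1c1ccc(OCc2ccccc2)c(OCc2ccccc2)c1
F3 | step 9 | (R)-5,7-dibenzyloxy-2-(3,4-dibenzyloxyphenyl)-3-isocyanato-2H-chromene | O=C=NC1=Cc2c(OCc3ccccc3)cc(OCc3ccccc3)cc2O[C@@H]1c1ccc(OCc2ccccc2)c(OCc2ccccc2)c1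
F4 | step 9 | (2R)-5,7-dibenzyloxy-2-(3,4-dibenzyloxyphenyl)chroman-3-one | O=C1Cc2c(OCc3ccccc3)cc(OCc3ccccc3)cc2O[C@@H]1c1ccc(OCc2ccccc2)c(OCc2ccccc2)c1
F5 | step 9 | (2R,3R)-5,7-dibenzyloxy-2-(3,4-dibenzyloxyphenyl)chroman-3-ol | O[C@@H]1Cc2c(OCc3ccccc3)cc(OCc3ccccc3)cc2O[C@@H]1c1ccc(OCc2ccccc2)c(OCc2ccccc2)c1
F6 | step 8 | 4-{[(2R)-5,7-dibenzyloxy-2-(3,4-dibenzyloxyphenyl)chroman-3-ylidene](dimethylphenylsilyloxy)methyl}-2-methoxyphenyl acetate, enol ether geometry not defined | COc1cc(C(O[Si](C)(C)c2ccccc2)=C2Cc3c(OCc4ccccc4)cc(OCc4ccccc4)cc3O[C@@H]2c2ccc(OCc3ccccc3)c(OCc3ccccc3)c2)ccc1OC(C)=O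
F7 | step 3 | racemic 5,7-dibenzyloxy-2-(3,4-dibenzyloxyphenyl)-2H-chromene-3-carbaldehyde | O=CC1=Cc2c(OCc3ccccc3)cc(OCc3ccccc3)cc2OC1c1ccc(OCc2ccccc2)c(OCc2ccccc2)c1
F8 | step 3 | (S)-5,7-dibenzyloxy-2-(3,4-dibenzyloxyphenyl)-2H-chromene-3-carbaldehyde | O=CC1=Cc2c(OCc3ccccc3)cc(OCc3ccccc3)cc2O[C@H]1c1ccc(OCc2ccccc2)c(OCc2ccccc2)c1
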